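**Plan**

- Retrosynthetic cuts: C4–Br (from the C4 alcohol, with inversion); C1–C2 of ring A (alkenyl triflate at C1, primary alkylborane at C2); C6–C7 and C6–C11 of ring B (double alkylation of a butyrolactone enolate by a bromochlorinated five-carbon dielectrophile).
- Locants: ring A = C1 (carries the exocyclic CH2), C2, C3, C4 (CHBr), C5 (CMe2), C6 (spiro); ring B = C6, C7, C8, C9 (CMeBr), C10 (CHCl), C11.
- Enabling feature: in ring A the alkene carbon C1, 1,1-disubstituted and carrying the exocyclic methylene, is bonded to the methylene C2. This is the C(sp2)–C(sp3) bond that an alkenyl triflate and a primary alkyl-9-BBN borane form, so ring A can close with its alkene already in place.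
- Forward order: a vinyl butyrolactone (C1, C4–C6) is spiro-annulated with the bromochloride chain (C7–C11) to give ring B; the lactone is opened to the C1 enol triflate; ring A closes by hydroboration and coupling; the C4 oxygen is exchanged for bromine.
- Stereochemistry: C9/C10 from a catalytic enantioselective bromochlorination of a Z allylic alcohol (anti addition); C4 from an oxazaborolidine reduction, inverted in the last step; C6 from ring closure anti to the vinyl group of the lactone.

Key step: step 12

Remark (assumption): in step 7 the ligand antipode that leads to the (2S,3S) bromochloride is used; the sense of induction would be checked by correlation on first use.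
Remark: the product of step 10 is a ring–chain tautomeric pair (hydroxy ketone and cyclic hemiketal); it is listed as the open form.

**Route**

Step 1
Reactants: 1 2,2-dimethylsuccinic anhydride
Product: 2 4-methoxy-2,2-dimethyl-4-oxobutanoic acid
Conditions: MeOH, reflux
Reagents that add atoms: methanol, CO
Why: Regioselective alcoholysis of an unsymmetrical cyclic anhydride: methanol should attack the carbonyl next to CH2 and not the one shielded by the quaternary carbon, leaving the free acid at the future C4 and the ester at the future C1.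

Step 2
Reactants: 2 4-methoxy-2,2-dimethyl-4-oxobutanoic acid; 3 tributyl(vinyl)stannane
Product: 5 methyl 3,3-dimethyl-4-oxohex-5-enoate, via acid chloride 4 (not isolated)
Conditions: (COCl)2, DMF (cat.), CH2Cl2, 0 to 23 °C; then 3, PdCl2(PPh3)2 (3 mol %), toluene, 60 °C
Reagents that add atoms: none
Why: Acid chloride formation followed by Stille acylation (zerovalent palladium inserts into the acyl C–Cl bond, vinyl is transferred from tin) should give the vinyl ketone under neutral conditions that spare the methyl ester and do not add to the new enone.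

Step 3
Reactants: 5 methyl 3,3-dimethyl-4-oxohex-5-enoate
Product: 7 (5S)-5-ethenyl-4,4-dimethyloxolan-2-one, via hydroxy ester 6 (not isolated)
Conditions: (R)-2-methyl-CBS-oxazaborolidine [(3aR)-1-methyl-3,3-diphenyltetrahydro-1H,3H-pyrrolo[1,2-c][1,3,2]oxazaborole] (0.2 equiv), catecholborane (1.5 equiv), toluene, −78 °C; MeOH; then TsOH·H2O (cat.), CH2Cl2, 23 °C
Reagents that add atoms: none
Why: Corey–Bakshi–Shibata reduction with the tertiary alkyl group as the large and vinyl as the small substituent should deliver hydride under control of the (R)-catalyst to give the (S)-carbinol at C4; the γ-hydroxy ester then lactonises (gem-dimethyl effect), and the lactone both stores the C4 oxygen and serves as the C6 pronucleophile.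

Step 4
Reactants: 8 4-bromobut-1-yne; 9 methyl chloroformate
Product: 10 methyl 5-bromopent-2-ynoate
Conditions: n-BuLi (1.0 equiv), THF, −78 °C; then 9, −78 to −20 °C
Reagents that add atoms: none
Why: C-acylation of a lithium acetylide with a chloroformate; deprotonation of the terminal alkyne is much faster than attack of the base on the primary bromide at −78 °C.

Step 5
Reactants: 10 methyl 5-bromopent-2-ynoate
Product: 11 methyl (2Z)-5-bromo-3-methylpent-2-enoate
Conditions: Me2CuLi (from MeLi and CuI, 1.2 equiv), THF, −78 °C; then MeOH, −78 °C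
Reagents that add atoms: lithium dimethylcuprate, [Li+].C[Cu-]C
Why: Conjugate addition of a Gilman cuprate to an ynoate (syn-carbocupration) with cold protonation of the alkenylcopper species should put the new methyl cis to hydrogen, the Z geometry that translates into a trans bromide/chloride pair in ring B.

Step 6
Reactants: 11 methyl (2Z)-5-bromo-3-methylpent-2-enoate
Product: 12 (2Z)-5-bromo-3-methylpent-2-en-1-ol
Conditions: iBu2AlH (2.5 equiv), CH2Cl2, −78 °C; aq. potassium sodium tartrate
Reagents that add atoms: none
Why: 1,2-Reduction of the conjugated ester to the allylic alcohol with diisobutylaluminium hydride, which should leave the alkene geometry and the primary bromide untouched.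

Step 7
Reactants: 12 (2Z)-5-bromo-3-methylpent-2-en-1-ol
Product: 13 (2S,3S)-3,5-dibromo-2-chloro-3-methylpentan-1-ol
Conditions: N-bromosuccinimide (1.1 equiv), ClTi(OiPr)3 (1.1 equiv), chiral tridentate Schiff-base ligand (salicylaldimine of a 1,1-diaryl amino alcohol, 20 mol %), hexanes, −20 °C
Reagents that add atoms: N-bromosuccinimide, O=C1CCC(=O)N1Br; chlorotitanium triisopropoxide, CC(C)O[Ti](Cl)(OC(C)C)OC(C)C
Why: Titanium-mediated catalytic enantioselective bromochlorination of an allylic alcohol: the ligand-bound titanium alkoxide should select the alkene face for bromenium transfer and deliver its chloride to the carbinol-proximal carbon from the opposite side, so anti addition across the Z alkene gives the tertiary bromide (C9) and secondary chloride (C10) as the (S,S) pair.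

Step 8
Reactants: 13 (2S,3S)-3,5-dibromo-2-chloro-3-methylpentan-1-ol
Product: 14 (2S,3S)-3,5-dibromo-2-chloro-3-methylpentyl trifluoromethanesulfonate
Conditions: Tf2O, 2,6-lutidine, CH2Cl2, −78 °C
Reagents that add atoms: trifluoromethanesulfonic anhydride, O=S(=O)(OS(=O)(=O)C(F)(F)F)C(F)(F)F
Why: O-Sulfonylation of the primary alcohol; the β-chlorine and the quaternary neighbour slow displacement at C11, so a triflate is needed there, and the same features should keep it stable until it is used.

Step 9
Reactants: 7 (5S)-5-ethenyl-4,4-dimethyloxolan-2-one; 14 (2S,3S)-3,5-dibromo-2-chloro-3-methylpentyl trifluoromethanesulfonate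
Product: 16 (3S,5R,7S,8S)-8-bromo-7-chloro-3-ethenyl-4,4,8-trimethyl-2-oxaspiro[4.5]decan-1-one, via monoalkylated lactone 15 (not isolated)
Conditions: LiN(iPr)2 (1.05 equiv), THF, −78 °C; 14, −78 to −40 °C; then LiN(iPr)2 (1.1 equiv), DMPU, −78 to 0 °C
Reagents that add atoms: none
Why: Spiroannulation by two SN2 enolate alkylations: the lithium lactone enolate should attack the primary triflate (C11) well before the primary bromide, and after a second deprotonation the 6-exo-tet closure onto C7 should occur on the enolate face anti to the C4 vinyl group, which sets C6 relative to C4 and hence, with enantiopure 14, relative to C9 and C10.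

Step 10
Reactants: 16 the spirolactone
Product: 18 1-[(1R,3S,4S)-4-bromo-3-chloro-1-[(3S)-3-hydroxy-2-methylpent-4-en-2-yl]-4-methylcyclohexyl]ethan-1-one (open form of the tautomeric pair), via enol ether 17 (not isolated)
Conditions: Cp2Ti(μ-Cl)(μ-CH2)AlMe2 (Tebbe reagent, 1.5 equiv), pyridine, THF–toluene, −40 to 0 °C; then 1 M HCl, THF, 0 °C
Reagents that add atoms: Tebbe reagent, C[Al-]1(C)C[Ti]([Cl+]1)(C1C=CC=C1)C1C=CC=C1; water, O
Why: Tebbe methylenation of the lactone carbonyl followed by acid hydrolysis of the exocyclic enol ether should give the C1 methyl ketone and free the C4 hydroxyl; cold, pyridine-buffered conditions and immediate hydrolysis are chosen so the allyl vinyl ether does not undergo a Lewis-acid-induced Claisen ring expansion.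

Step 11
Reactants: 18 the hydroxy ketone
Product: 20 1-[(1R,3S,4S)-4-bromo-3-chloro-4-methyl-1-[(3S)-2-methyl-3-(triethylsilyloxy)pent-4-en-2-yl]cyclohexyl]ethenyl trifluoromethanesulfonate, via hydroxy enol triflate 19 (not isolated)
Conditions: KN(SiMe3)2 (2.2 equiv), THF, −78 to −40 °C; PhNTf2 (1.05 equiv), −78 °C; then Et3SiOTf (2 equiv), −78 °C
Reagents that add atoms: N-phenylbis(trifluoromethanesulfonimide), O=S(=O)(N(c1ccccc1)S(=O)(=O)C(F)(F)F)C(F)(F)F; triethylsilyl trifluoromethanesulfonate, CC[Si](CC)(CC)OS(=O)(=O)C(F)(F)F
Why: Enolate O-triflation with in-situ O-silylation: two equivalents of base should pull the ring–chain equilibrium to the open alkoxide enolate (only the methyl group can enolise), the triflimide should sulfonylate the enolate oxygen in preference to the hindered neopentylic alkoxide, and the silyl triflate then caps the alkoxide at −78 °C, before triflyl transfer from the enol oxygen to the alkoxide can set in on warming.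

Step 12
Reactants: 20 the enol triflate triethylsilyl ether
Product: 22 (4S,6S,9S,10S)-9-bromo-10-chloro-5,5,9-trimethyl-1-methylidene-4-(triethylsilyloxy)spiro[5.5]undecane (plan locants), via alkylborane 21 (not isolated)
Conditions: 9-BBN-H (1.5 equiv), THF, 0 to 23 °C; then PdCl2(dppf) (10 mol %), AsPh3 (10 mol %), Cs2CO3 (3 equiv), DMF–THF–H2O, 23 to 50 °C
Reagents that add atoms: none
Why: 9-BBN adds to the monosubstituted vinyl group in the anti-Markovnikov sense and places boron on C2; zerovalent palladium then inserts into the C1–OTf bond, the base-activated borate hands C2 to palladium within the molecule, and reductive elimination forms C1–C2. The closest known reaction type is the one-flask hydroboration and intramolecular B-alkyl Suzuki–Miyaura coupling of 2-halo- or 2-triflyloxy-1,ω-dienes to methylenecycloalkanes. Ring A closes as a six-membered carbocycle by C(sp2)–C(sp3) reductive elimination from a seven-membered palladacycle, leaving the alkene exocyclic at C1. No stereocentre is formed, and C4, C6, C9 and C10 are not epimerisable under the mildly basic conditions. Only chemoselectivity is needed: 9-BBN should choose the unhindered vinyl group over the electron-poor 1,1-disubstituted triflyloxy alkene, and palladium should choose the alkenyl triflate over the unactivated tertiary bromide and secondary chloride, which should not undergo oxidative addition with this catalyst at 23–50 °C. The wide bite angle of dppf and the AsPh3 additive should favour transmetallation and reductive elimination over β-hydride elimination of the alkylpalladium intermediate.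

Step 13
Reactants: 22 the spirocyclic triethylsilyl ether
Product: 23 (4S,6S,9S,10S)-9-bromo-10-chloro-5,5,9-trimethyl-1-methylidenespiro[5.5]undecan-4-ol (plan locants)
Conditions: HF·pyridine, pyridine, THF, 0 to 23 °C
Reagents that add atoms: none
Why: Fluoride-induced cleavage of the silyl ether; buffered HF·pyridine should be neither basic enough to eliminate the tertiary bromide nor acidic enough to isomerise the exocyclic alkene.

Step 14
Reactants: 23 the C4 alcohol
Product: 24 obtusane, (4R,6S,9S,10S)-4,9-dibromo-10-chloro-5,5,9-trimethyl-1-methylidenespiro[5.5]undecane (plan locants)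
Conditions: CBr4 (3 equiv), P(n-C8H17)3 (3 equiv), toluene, 70 °C
Reagents that add atoms: carbon tetrabromide, BrC(Br)(Br)Br
Why: Appel bromination: bromide should displace the alkoxyphosphonium group from the rear (SN2), turning the (4S)-alcohol into the (4R)-bromide with inversion; the small, strongly nucleophilic trialkylphosphine and the non-polar solvent are chosen to favour displacement over ionisation at this neopentylic secondary carbon.

**Compound list**

1 | 2,2-dimethylsuccinic anhydride | CC1(C)CC(=O)OC1=O | starting material
2 | 4-methoxy-2,2-dimethyl-4-oxobutanoic acid | COC(=O)CC(C)(C)C(=O)O | intermediate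
3 | tributyl(vinyl)stannane | C=C[Sn](CCCC)(CCCC)CCCC | starting material
4 | methyl 4-chloro-3,3-dimethyl-4-oxobutanoate (acid chloride) | COC(=O)CC(C)(C)C(=O)Cl | intermediate (not isolated)
5 | methyl 3,3-dimethyl-4-oxohex-5-enoate | COC(=O)CC(C)(C)C(=O)C=C | intermediate
6 | methyl (4S)-4-hydroxy-3,3-dimethylhex-5-enoate (hydroxy ester) | COC(=O)CC(C)(C)[C@@H](O)C=C | intermediate (not isolated)
7 | (5S)-5-ethenyl-4,4-dimethyloxolan-2-one | O=C1O[C@@H](C=C)C(C)(C)C1 | intermediate
8 | 4-bromobut-1-yne | BrCCC#C | starting material
9 | methyl chloroformate | COC(=O)Cl | starting material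
10 | methyl 5-bromopent-2-ynoate | COC(=O)C#CCCBr | intermediate
11 | methyl (2Z)-5-bromo-3-methylpent-2-enoate | COC(=O)/C=C(/C)CCBr | intermediate
12 | (2Z)-5-bromo-3-methylpent-2-en-1-ol | OC/C=C(/C)CCBr | intermediate
13 | (2S,3S)-3,5-dibromo-2-chloro-3-methylpentan-1-ol | BrCC[C@](C)(Br)[C@@H](Cl)CO | intermediate
14 | (2S,3S)-3,5-dibromo-2-chloro-3-methylpentyl trifluoromethanesulfonate | BrCC[C@](C)(Br)[C@@H](Cl)COS(=O)(=O)C(F)(F)F | intermediate
15 | (5S)-3-[(2S,3S)-3,5-dibromo-2-chloro-3-methylpentyl]-5-ethenyl-4,4-dimethyloxolan-2-one (monoalkylated lactone, both C3 epimers) | O=C1O[C@@H](C=C)C(C)(C)C1C[C@H](Cl)[C@@](C)(Br)CCBr | intermediate (not isolated)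
16 | (3S,5R,7S,8S)-8-bromo-7-chloro-3-ethenyl-4,4,8-trimethyl-2-oxaspiro[4.5]decan-1-one | O=C1O[C@@H](C=C)C(C)(C)[C@]12CC[C@](C)(Br)[C@@H](Cl)C2 | intermediate
17 | (3S,5R,7S,8S)-8-bromo-7-chloro-3-ethenyl-4,4,8-trimethyl-1-methylidene-2-oxaspiro[4.5]decane (enol ether) | C=C1O[C@@H](C=C)C(C)(C)[C@]12CC[C@](C)(Br)[C@@H](Cl)C2 | intermediate (not isolated)
18 | 1-[(1R,3S,4S)-4-bromo-3-chloro-1-[(3S)-3-hydroxy-2-methylpent-4-en-2-yl]-4-methylcyclohexyl]ethan-1-one (in equilibrium with its cyclic hemiketal) | CC(=O)[C@@]1(CC[C@](C)(Br)[C@@H](Cl)C1)C(C)(C)[C@@H](O)C=C | intermediate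
19 | 1-[(1R,3S,4S)-4-bromo-3-chloro-1-[(3S)-3-hydroxy-2-methylpent-4-en-2-yl]-4-methylcyclohexyl]ethenyl trifluoromethanesulfonate (present as its potassium alkoxide) | C=C(OS(=O)(=O)C(F)(F)F)[C@@]1(CC[C@](C)(Br)[C@@H](Cl)C1)C(C)(C)[C@@H](O)C=C | intermediate (not isolated)
20 | 1-[(1R,3S,4S)-4-bromo-3-chloro-4-methyl-1-[(3S)-2-methyl-3-(triethylsilyloxy)pent-4-en-2-yl]cyclohexyl]ethenyl trifluoromethanesulfonate | C=C(OS(=O)(=O)C(F)(F)F)[C@@]1(CC[C@](C)(Br)[C@@H](Cl)C1)C(C)(C)[C@@H](O[Si](CC)(CC)CC)C=C | intermediate
21 | 1-[(1R,3S,4S)-1-[(3S)-5-(9-borabicyclo[3.3.1]nonan-9-yl)-2-methyl-3-(triethylsilyloxy)pentan-2-yl]-4-bromo-3-chloro-4-methylcyclohexyl]ethenyl trifluoromethanesulfonate (alkylborane) | C=C(OS(=O)(=O)C(F)(F)F)[C@@]1(CC[C@](C)(Br)[C@@H](Cl)C1)C(C)(C)[C@@H](O[Si](CC)(CC)CC)CCB1C2CCCC1CCC2 | intermediate (not isolated)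
22 | (4S,6S,9S,10S)-9-bromo-10-chloro-5,5,9-trimethyl-1-methylidene-4-(triethylsilyloxy)spiro[5.5]undecane | C=C1CC[C@H](O[Si](CC)(CC)CC)C(C)(C)[C@]12CC[C@](C)(Br)[C@@H](Cl)C2 | intermediate
23 | (4S,6S,9S,10S)-9-bromo-10-chloro-5,5,9-trimethyl-1-methylidenespiro[5.5]undecan-4-ol | C=C1CC[C@H](O)C(C)(C)[C@]12CC[C@](C)(Br)[C@@H](Cl)C2 | intermediate
24 | obtusane, (4R,6S,9S,10S)-4,9-dibromo-10-chloro-5,5,9-trimethyl-1-methylidenespiro[5.5]undecane | C=C1CC[C@@H](Br)C(C)(C)[C@]12CC[C@](C)(Br)[C@@H](Cl)C2 | target

**Step count and risks**

Total step count: 14. Longest linear sequence: 11 steps (steps 4–14, from 8); the lactone branch (steps 1–3) joins at step 9.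

Steps most likely to fail:

1. Step 9. C-alkylation of the neopentyl-flanked enolate at the β-branched, β-chlorinated triflate may be slow enough for O-alkylation or base-induced loss of triflic acid to take over. In the second stage, elimination at the tertiary bromide or 3-exo-tet closure onto the secondary chloride may compete with the six-membered ring closure. The facial preference of the ring closure is also argued from sterics and is not secured. Fallback, setting out from 7 and 13 and returning at 16, makes the C6–C11 bond by carbonyl olefination instead of displacement. Lactone 7 is converted with LiN(iPr)2 and ClP(O)(OEt)2, then excess LiN(iPr)2 (oxygen-to-carbon phosphoryl shift), into the α-phosphono lactone diethyl [(5S)-5-ethenyl-4,4-dimethyl-2-oxooxolan-3-yl]phosphonate F1. Alcohol 13 is oxidised with Dess–Martin periodinane to the α-chloro aldehyde (2S,3S)-3,5-dibromo-2-chloro-3-methylpentanal F2, which is used at once and kept cold. A Horner–Wadsworth–Emmons reaction under Masamune–Roush conditions (LiCl, iPr2NEt, MeCN, 0 °C), whose weak amine base should not enolise the aldehyde, joins them as the alkylidene lactone F3. Conjugate reduction with LiBH(s-Bu)3 in THF at −78 °C then generates the C6 enolate regiospecifically, and warming with DMPU closes ring B onto the C7 bromide to give 16.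

2. Step 14. The alkoxyphosphonium ion at the neopentylic C4 may ionise, with methyl migration from C5 or loss of a proton from C3, instead of being displaced from the rear. Fallback, setting out from 23 and returning at 24, uses an isolated sulfonate and a soluble bromide salt, with no phosphonium intermediate and no hydrogen bromide. Chloromethanesulfonyl chloride and pyridine in CH2Cl2 at 0 °C convert 23 into its chloromethanesulfonate F4. LiBr in DMF at 50 °C should then displace it with inversion to give 24.

3. Step 11. The cyclic hemiketal alkoxide may fail to open and enolise, the triflimide may sulfonylate the secondary alkoxide in competition with the enolate, or the alkoxide may take over the triflyl group from the enol triflate before it is silylated. Fallback, setting out from 16 and returning at 23, avoids hemiketal, free alkoxide and triflate and closes ring A by the same C1–C2 coupling with an alkenyl bromide. iBu2AlH (1.1 equiv, CH2Cl2, −78 °C) reduces 16 to the lactol F5. Dimethyl (1-diazo-2-oxopropyl)phosphonate with K2CO3 in MeOH (Ohira–Bestmann alkynylation) gives the hydroxy alkyne F6. tert-Butyldimethylsilyl triflate and 2,6-lutidine give the silyl ether alkyne F7. Bromoboration of the terminal alkyne with B-bromo-9-BBN and protonolysis with acetic acid give the 2-bromoalkene F8. 9-BBN-H then forms the alkylborane F9, which with PdCl2(dppf), AsPh3 and Cs2CO3 closes ring A to the tert-butyldimethylsilyl ether F10. HF·pyridine then gives 23.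

**Further compounds**

F1 | step 9 | diethyl [(5S)-5-ethenyl-4,4-dimethyl-2-oxooxolan-3-yl]phosphonate (both C3 epimers) | CCOP(=O)(OCC)C1C(=O)O[C@@H](C=C)C1(C)C
F2 | step 9 | (2S,3S)-3,5-dibromo-2-chloro-3-methylpentanal | BrCC[C@](C)(Br)[C@@H](Cl)C=O
F3 | step 9 | (5S)-3-[(2S,3S)-3,5-dibromo-2-chloro-3-methylpentylidene]-5-ethenyl-4,4-dimethyloxolan-2-one (E/Z mixture) | O=C1O[C@@H](C=C)C(C)(C)C1=C[C@H](Cl)[C@@](C)(Br)CCBr
F4 | step 14 | chloromethanesulfonate of 23, (4S,6S,9S,10S)-9-bromo-10-chloro-5,5,9-trimethyl-1-methylidenespiro[5.5]undecan-4-yl chloromethanesulfonate | C=C1CC[C@H](OS(=O)(=O)CCl)C(C)(C)[C@]12CC[C@](C)(Br)[C@@H](Cl)C2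
F5 | step 11 | lactol of 16, (3S,5R,7S,8S)-8-bromo-7-chloro-3-ethenyl-4,4,8-trimethyl-2-oxaspiro[4.5]decan-1-ol (both C1 epimers) | OC1O[C@@H](C=C)C(C)(C)[C@]12CC[C@](C)(Br)[C@@H](Cl)C2
F6 | step 11 | (3S)-4-[(1S,3S,4S)-4-bromo-3-chloro-1-ethynyl-4-methylcyclohexyl]-4-methylpent-1-en-3-ol | C#C[C@@]1(CC[C@](C)(Br)[C@@H](Cl)C1)C(C)(C)[C@@H](O)C=C
F7 | step 11 | tert-butyldimethylsilyl ether of F6 | C#C[C@@]1(CC[C@](C)(Br)[C@@H](Cl)C1)C(C)(C)[C@@H](O[Si](C)(C)C(C)(C)C)C=C
F8 | step 11 | 2-bromoalkene from F7 (1-bromoethenyl group on C6, configurations as in 20) | C=C(Br)[C@@]1(CC[C@](C)(Br)[C@@H](Cl)C1)C(C)(C)[C@@H](O[Si](C)(C)C(C)(C)C)C=C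
F9 | step 11 | B-alkyl-9-BBN adduct of F8 (boron on C2) | C=C(Br)[C@@]1(CC[C@](C)(Br)[C@@H](Cl)C1)C(C)(C)[C@@H](O[Si](C)(C)C(C)(C)C)CCB1C2CCCC1CCC2
F10 | step 11 | (4S,6S,9S,10S)-9-bromo-4-(tert-butyldimethylsilyloxy)-10-chloro-5,5,9-trimethyl-1-methylidenespiro[5.5]undecane | C=C1CC[C@H](O[Si](C)(C)C(C)(C)C)C(C)(C)[C@]12CC[C@](C)(Br)[C@@H](Cl)C2
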